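**Plan**
- Retrosynthetic cuts: the silyl mask on the one free phenol; the last dihydropyran ring at its O–C(ketal) and CH2–CH bonds; the first ketal ring in the same way; the diarylmethane C–C bond; the dihydrobenzofuran back to a bromophenol and isoprene.
- Enabling feature: each ketal ring is a 2-alkoxychroman, a phenolic O and an ortho benzylic CH2 bridged by the O,O-ketal carbon and its neighbouring CH. This is the imprint of a [4+2] addition of an o-quinone methide (C=C–C=O of the arene) to the ring C=C of (R)-3,5-dimethyl-2,3-dihydrofuran, the presumed biosynthetic event.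
- Forward order: 2,4,6-trihydroxybenzaldehyde → para-O-silyl ether → C-benzylation with the dihydrobenzofuran fragment → aminomethylation of the last free ring carbon → first ketal ring (closure possible only onto the one free ortho oxygen) → the formyl group, carried from the start, becomes the second quinone methide → last ring → desilylation.
- Stereochemistry: the methyl centre of the dihydrofuran comes from an Evans propargylation and steers both cycloadditions (anti addition, cis fusion). The dihydrobenzofuran centre comes from an enantioselective palladium-catalysed heteroannulation of isoprene.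

Key step: step 11

Assumption: the chiral ligand of step 4 is available in both enantiomeric forms and the one giving the (S)-product is used; (R)-4-methyldihydrofuran-2(3H)-one, needed only in a fallback, is taken as purchasable.

Step 1
Reactants: 1 (S)-4-benzyl-3-propanoyl-1,3-oxazolidin-2-one; 2 3-bromoprop-1-yne
Product: 4 (S)-4-benzyl-3-[(2R)-2-methylpent-4-ynoyl]-1,3-oxazolidin-2-one, via sodium Z-enolate 3 (not isolated)
Conditions: NaN(SiMe3)2, THF, −78 °C; then 2, −78 to −40 °C
Reagents that add atoms: none
Why: Evans asymmetric alkylation, in which the chelated Z-enolate is propargylated on the face opposite the benzyl group of the auxiliary, which should set the (R) methyl-bearing centre.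

Step 2
Reactants: 4 (S)-4-benzyl-3-[(2R)-2-methylpent-4-ynoyl]-1,3-oxazolidin-2-one
Product: 5 (2R)-2-methylpent-4-yn-1-ol
Conditions: LiBH4, H2O (1 equiv), Et2O, 0 °C
Reagents that add atoms: none
Why: Reductive cleavage of the N-acyl oxazolidinone by borohydride should give the primary alcohol without touching the alkyne or the α-stereocentre.

Step 3
Reactants: 5 (2R)-2-methylpent-4-yn-1-ol
Product: 7 (3R)-3,5-dimethyl-2,3-dihydrofuran, via exocyclic enol ether 6 (not isolated)
Conditions: NaNH2 (5 mol %), neat, 110–130 °C, product distilled off as it forms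
Reagents that add atoms: none
Why: Base-catalysed 5-exo-dig hydroalkoxylation of the alkynol followed by prototropic shift of the exocyclic double bond into the ring gives the trisubstituted enol ether; the methyl-bearing carbon takes no part, so its configuration should be kept.

Step 4
Reactants: 8 3-bromo-4-hydroxybenzaldehyde; 9 isoprene
Product: 10 (2S)-2-(prop-1-en-2-yl)-2,3-dihydro-1-benzofuran-5-carbaldehyde
Conditions: Pd2(dba)3·CHCl3 (2.5 mol %), TY-Phos-type chiral sulfinamide phosphine ligand (S-selective enantiomer, 10 mol %), PhONa (2 equiv), 9 (5 equiv), toluene, 80 °C, sealed tube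
Reagents that add atoms: none
Why: Enantioselective Heck/Tsuji–Trost heteroannulation: oxidative addition of the aryl bromide to zerovalent palladium, arylpalladation of the less substituted alkene of isoprene (aryl to the terminal CH2) and ligand-controlled C–O bond formation at the internal allyl terminus close the dihydrofuran ring and set C2.

Step 5
Reactants: 10 (2S)-2-(prop-1-en-2-yl)-2,3-dihydro-1-benzofuran-5-carbaldehyde
Product: 11 [(2S)-2-(prop-1-en-2-yl)-2,3-dihydro-1-benzofuran-5-yl]methanol
Conditions: NaBH4, MeOH, 0 °C
Reagents that add atoms: none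
Why: Chemoselective hydride reduction of the aryl aldehyde, which leaves the alkene and the stereocentre untouched.

Step 6
Reactants: 12 2,4,6-trihydroxybenzaldehyde
Product: 13 2,6-dihydroxy-4-[(triisopropylsilyl)oxy]benzaldehyde
Conditions: iPr3SiCl (1.05 equiv), imidazole (2.2 equiv), DMF, −20 to 0 °C
Reagents that add atoms: triisopropylsilyl chloride, CC(C)[Si](Cl)(C(C)C)C(C)C
Why: Selective phenol silylation: the para hydroxyl is the most acidic and the only one not held in a hydrogen bond to the formyl group, so one equivalent of the bulky silyl chloride should react there.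

Step 7
Reactants: 13 2,6-dihydroxy-4-[(triisopropylsilyl)oxy]benzaldehyde; 11 [(2S)-2-(prop-1-en-2-yl)-2,3-dihydro-1-benzofuran-5-yl]methanol
Product: 14 2,6-dihydroxy-3-{[(2S)-2-(prop-1-en-2-yl)-2,3-dihydro-1-benzofuran-5-yl]methyl}-4-[(triisopropylsilyl)oxy]benzaldehyde
Conditions: 13 (3 equiv), Sc(OTf)3 (5 mol %), 4 Å molecular sieves, CH2Cl2, 0 °C to rt
Reagents that add atoms: none
Why: Lewis-acid-catalysed Friedel–Crafts benzylation in which the activated p-alkoxybenzyl alcohol alkylates one of the two equivalent, oxygen-flanked ring carbons of 13 (used in excess to suppress double benzylation); no stereocentre is formed and the mild acid should leave the allylic aryl ether centre intact.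

Step 8
Reactants: 14 2,6-dihydroxy-3-{[(2S)-2-(prop-1-en-2-yl)-2,3-dihydro-1-benzofuran-5-yl]methyl}-4-[(triisopropylsilyl)oxy]benzaldehyde
Product: 15 3-[(dimethylamino)methyl]-2,6-dihydroxy-5-{[(2S)-2-(prop-1-en-2-yl)-2,3-dihydro-1-benzofuran-5-yl]methyl}-4-[(triisopropylsilyl)oxy]benzaldehyde
Conditions: CH2=NMe2 iodide (1.2 equiv), CH2Cl2, 0 °C to rt; then aq. NaHCO3
Reagents that add atoms: N,N-dimethylmethyleneiminium iodide (Eschenmoser's salt), C=[N+](C)C.[I-]
Why: Mannich aminomethylation with a preformed iminium salt at the only unsubstituted ring carbon, which lies ortho to a free hydroxyl.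

Step 9
Reactants: 15 (Mannich base); 7 (3R)-3,5-dimethyl-2,3-dihydrofuran
Product: 17 (3R,3aR,9aR)-7-hydroxy-3,9a-dimethyl-6-{[(2S)-2-(prop-1-en-2-yl)-2,3-dihydro-1-benzofuran-5-yl]methyl}-5-[(triisopropylsilyl)oxy]-2,3,3a,9a-tetrahydro-4H-furo[2,3-b]chromene-8-carbaldehyde, via o-quinone methide 16 (not isolated)
Conditions: 7 (5 equiv), toluene, 100 °C, sealed tube
Reagents that add atoms: none
Why: Thermal loss of dimethylamine from the zwitterionic phenolic Mannich base gives the formyl-substituted o-quinone methide, which undergoes an inverse-demand hetero-Diels–Alder reaction with the enol ether; the silyl ether blocks the other ortho oxygen so only one ketal regioisomer can form, and suprafacial addition anti to the C3 methyl of 7 should set the cis ring fusion and both new centres.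

Step 10
Reactants: 17 (ketal aldehyde)
Product: 18 (3R,3aR,9aR)-8-[(dimethylamino)methyl]-3,9a-dimethyl-6-{[(2S)-2-(prop-1-en-2-yl)-2,3-dihydro-1-benzofuran-5-yl]methyl}-5-[(triisopropylsilyl)oxy]-2,3,3a,9a-tetrahydro-4H-furo[2,3-b]chromen-7-ol
Conditions: Me2NH (2 M in THF, 3 equiv), NaBH(OAc)3 (1.5 equiv), 1,2-dichloroethane, rt
Reagents that add atoms: dimethylamine, CNC
Why: Reductive amination of the salicylaldehyde gives a stable Mannich base; it is preferred to reduction to the benzylic alcohol, which on so electron-rich a ring would be prone to ionise and be reduced further to a methyl group.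

Step 11
Reactants: 18 (Mannich base); 7 (3R)-3,5-dimethyl-2,3-dihydrofuran
Product: 21 triisopropylsilyl ether of the target (silyl group on the remaining phenolic oxygen), via trimethylammonium iodide 19 (not isolated), via o-quinone methide 20 (not isolated)
Conditions: MeI (3 equiv), MeCN, rt, then volatiles removed; 7 (5 equiv), iPr2NEt (1.5 equiv), toluene, 60 °C, sealed tube
Reagents that add atoms: none
Why: N-Methylation gives ammonium salt 19, from which the amine base removes the phenolic proton and trimethylamine leaves in a 1,4-elimination to give o-quinone methide 20 (exocyclic CH2 on C8, carbonyl at C7), which is captured by the enol ether C4=C5 bond of 7 in an inverse-electron-demand hetero-Diels–Alder reaction. The closest known reaction type is the [4+2] cycloaddition of quinone methides released from phenolic Mannich-base methiodides with cyclic enol ethers to give 2-alkoxychroman ketals. The dihydropyran ring is closed by a concerted, asynchronous cycloaddition in which the benzylic CH2–C bond runs ahead of the O–C(ketal) bond, and suprafacial addition across the ring alkene makes the cis ring fusion compulsory. Both new stereocentres (the ring-fusion CH and the methyl-bearing ketal carbon) are controlled by the C3 methyl group of 7, which sits next to the carbon that bonds first and shields its own face, so addition should occur anti to it. The step needs site-, regio- and chemoselectivity: only one quinone methide can form because the other ortho oxygen is already in the first ketal ring and the para oxygen is silylated, the polarised enol ether delivers its oxygen-bearing carbon to the quinone methide oxygen, every ring carbon is substituted so no Friedel–Crafts dimer can arise, and the electron-rich enol ether in excess should outcompete the isopropenyl group. The non-acidic generation keeps the enol ether, the first ketal and the isopropenyl dihydrobenzofuran intact.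

Step 12
Reactants: 21 (silyl ether of the target)
Product: 22 target CNP0131395.1
Conditions: Bu4NF (1.1 equiv), THF, 0 °C; pH 7 phosphate buffer work-up
Reagents that add atoms: none
Why: Fluoride cleavage of the aryl silyl ether; basic conditions and a neutral work-up are chosen because acid could open the first ketal ring and let it re-close onto the freed neighbouring phenol.

**Compound list**
1 | (S)-4-benzyl-3-propanoyl-1,3-oxazolidin-2-one | CCC(=O)N1[C@@H](Cc2ccccc2)COC1=O | starting material
2 | 3-bromoprop-1-yne (propargyl bromide) | C#CCBr | starting material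
3 | sodium Z-enolate of 1 | C/C=C(\[O-])N1[C@@H](Cc2ccccc2)COC1=O.[Na+] | intermediate
4 | (S)-4-benzyl-3-[(2R)-2-methylpent-4-ynoyl]-1,3-oxazolidin-2-one | C#CC[C@@H](C)C(=O)N1[C@@H](Cc2ccccc2)COC1=O | intermediate
5 | (2R)-2-methylpent-4-yn-1-ol | C#CC[C@@H](C)CO | intermediate
6 | (4R)-4-methyl-2-methylideneoxolane (exocyclic enol ether) | C=C1C[C@@H](C)CO1 | intermediate
7 | (3R)-3,5-dimethyl-2,3-dihydrofuran | C[C@H]1COC(C)=C1 | intermediate
8 | 3-bromo-4-hydroxybenzaldehyde | O=Cc1ccc(O)c(Br)c1 | starting material
9 | isoprene | C=CC(C)=C | starting material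
10 | (2S)-2-(prop-1-en-2-yl)-2,3-dihydro-1-benzofuran-5-carbaldehyde | C=C(C)[C@@H]1Cc2cc(C=O)ccc2O1 | intermediate
11 | [(2S)-2-(prop-1-en-2-yl)-2,3-dihydro-1-benzofuran-5-yl]methanol | C=C(C)[C@@H]1Cc2cc(CO)ccc2O1 | intermediate
12 | 2,4,6-trihydroxybenzaldehyde | O=Cc1c(O)cc(O)cc1O | starting material
13 | 2,6-dihydroxy-4-[(triisopropylsilyl)oxy]benzaldehyde | O=Cc1c(O)cc(O[Si](C(C)C)(C(C)C)C(C)C)cc1O | intermediate
14 | 2,6-dihydroxy-3-{[(2S)-2-(prop-1-en-2-yl)-2,3-dihydro-1-benzofuran-5-yl]methyl}-4-[(triisopropylsilyl)oxy]benzaldehyde | C=C(C)[C@@H]1Cc2cc(Cc3c(O)c(C=O)c(O)cc3O[Si](C(C)C)(C(C)C)C(C)C)ccc2O1 | intermediate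
15 | 3-[(dimethylamino)methyl]-2,6-dihydroxy-5-{[(2S)-2-(prop-1-en-2-yl)-2,3-dihydro-1-benzofuran-5-yl]methyl}-4-[(triisopropylsilyl)oxy]benzaldehyde | C=C(C)[C@@H]1Cc2cc(Cc3c(O)c(C=O)c(O)c(CN(C)C)c3O[Si](C(C)C)(C(C)C)C(C)C)ccc2O1 | intermediate
16 | o-quinone methide from 15 (exocyclic CH2 at the former aminomethyl carbon, C=O at the adjacent former phenol carbon next to the formyl-bearing carbon) | C=C(C)[C@@H]1Cc2cc(CC3=C(O[Si](C(C)C)(C(C)C)C(C)C)C(=C)C(=O)C(C=O)=C3O)ccc2O1 | intermediate
17 | (3R,3aR,9aR)-7-hydroxy-3,9a-dimethyl-6-{[(2S)-2-(prop-1-en-2-yl)-2,3-dihydro-1-benzofuran-5-yl]methyl}-5-[(triisopropylsilyl)oxy]-2,3,3a,9a-tetrahydro-4H-furo[2,3-b]chromene-8-carbaldehyde | C=C(C)[C@@H]1Cc2cc(Cc3c(O)c(C=O)c4O[C@@]5(C)OC[C@H](C)[C@H]5Cc4c3O[Si](C(C)C)(C(C)C)C(C)C)ccc2O1 | intermediate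
18 | (3R,3aR,9aR)-8-[(dimethylamino)methyl]-3,9a-dimethyl-6-{[(2S)-2-(prop-1-en-2-yl)-2,3-dihydro-1-benzofuran-5-yl]methyl}-5-[(triisopropylsilyl)oxy]-2,3,3a,9a-tetrahydro-4H-furo[2,3-b]chromen-7-ol | C=C(C)[C@@H]1Cc2cc(Cc3c(O)c(CN(C)C)c4O[C@@]5(C)OC[C@H](C)[C@H]5Cc4c3O[Si](C(C)C)(C(C)C)C(C)C)ccc2O1 | intermediate
19 | trimethylammonium iodide from 18 (N-methylated Mannich base) | C=C(C)[C@@H]1Cc2cc(Cc3c(O)c(C[N+](C)(C)C)c4O[C@@]5(C)OC[C@H](C)[C@H]5Cc4c3O[Si](C(C)C)(C(C)C)C(C)C)ccc2O1.[I-] | intermediate
20 | o-quinone methide from 19 (8-methylidene, 7-oxo; first ketal ring, silyl ether and benzyl group in place) | C=C(C)[C@@H]1Cc2cc(CC3=C(O[Si](C(C)C)(C(C)C)C(C)C)C4=C(O[C@@]5(C)OC[C@H](C)[C@H]5C4)C(=C)C3=O)ccc2O1 | intermediate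
21 | triisopropylsilyl ether of the target (both ketal rings closed) | C=C(C)[C@@H]1Cc2cc(Cc3c(O[Si](C(C)C)(C(C)C)C(C)C)c4c(c5c3O[C@@]3(C)OC[C@H](C)[C@H]3C5)O[C@@]3(C)OC[C@H](C)[C@H]3C4)ccc2O1 | intermediate
22 | CNP0131395.1 | C=C(C)[C@@H]1Cc2cc(Cc3c(O)c4c(c5c3O[C@@]3(C)OC[C@H](C)[C@H]3C5)O[C@@]3(C)OC[C@H](C)[C@H]3C4)ccc2O1 | target

**Totals**
Total step count: 12. Longest linear sequence: 8 steps (steps 4, 5, 7, 8, 9, 10, 11, 12).

**Steps most likely to fail**

Step 7 (Friedel–Crafts benzylation). What may go wrong: double benzylation of the symmetric phenol, or cationic side reactions of the isopropenyl dihydrobenzofuran (oligomerisation, opening of the allylic aryl ether with loss of configuration) under the Lewis acid. The fallback replaces the cationic coupling by a cross-coupling and sets out from 13 and 11. Iodination of 13 (N-iodosuccinimide, 1.0 equiv, MeCN, 0 °C) would give 3-iodo-2,6-dihydroxy-4-[(triisopropylsilyl)oxy]benzaldehyde F1. Alcohol 11 would be converted with PPh3 and N-chlorosuccinimide (CH2Cl2, 0 °C) into the benzylic chloride F2 and then with Zn dust and LiCl in THF into the benzylzinc chloride F3. Negishi coupling of F1 (phenols deprotonated first with NaH) with F3 (Pd(OAc)2, SPhos, THF, rt) comes back to the route at 14.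

Step 11 (key cycloaddition). What may go wrong: poor facial selectivity of the cycloaddition, or diversion of the quinone methide before it meets the enol ether. The fallback builds the same ring stepwise by known chemistry and sets out from 18. Its methiodide 19 would be added at −78 °C to an excess of the lithium enolate of (R)-4-methyldihydrofuran-2(3H)-one F4 (from the lactone C[C@H]1COC(=O)C1 and LiN(iPr)2 in THF). The enolate first releases the quinone methide and then adds to its methylene carbon trans to the ring methyl group, which should give the (3R,4R)-lactone F5. MeLi (THF, −78 °C) would convert it into the methyl lactol F6. Pyridinium p-toluenesulfonate in CH2Cl2 would then close the ketal onto the neighbouring phenol, the silyl ether still blocking the other one, and the sequence comes back to the route at 21.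

Step 4 (asymmetric heteroannulation). What may go wrong: insufficient enantioselectivity, or arylpalladation at the wrong alkene of isoprene. The fallback gives up asymmetric catalysis for resolution and sets out from 8 and 9. The same annulation without chiral ligand (Pd(OAc)2, dppf, Na2CO3, DMF, 100 °C) would give the racemic aldehyde F7, NaBH4 in MeOH the racemic alcohol F8, and preparative chromatography on a chiral stationary phase would deliver the (S)-enantiomer, coming back to the route at 11.

Further compounds
F1 | step 7 | 3-iodo-2,6-dihydroxy-4-[(triisopropylsilyl)oxy]benzaldehyde | O=Cc1c(O)cc(O[Si](C(C)C)(C(C)C)C(C)C)c(I)c1O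
F2 | step 7 | (2S)-5-(chloromethyl)-2-(prop-1-en-2-yl)-2,3-dihydro-1-benzofuran | C=C(C)[C@@H]1Cc2cc(CCl)ccc2O1
F3 | step 7 | {[(2S)-2-(prop-1-en-2-yl)-2,3-dihydro-1-benzofuran-5-yl]methyl}zinc chloride | C=C(C)[C@@H]1Cc2cc(C[Zn]Cl)ccc2O1
F4 | step 11 | lithium enolate of (R)-4-methyldihydrofuran-2(3H)-one | C[C@H]1COC([O-])=C1.[Li+]
F5 | step 11 | (3R,4R)-lactone: 18 with the dimethylaminomethyl group replaced by a (4-methyl-2-oxooxolan-3-yl)methyl group | C=C(C)[C@@H]1Cc2cc(Cc3c(O)c(C[C@@H]4[C@@H](C)COC4=O)c4O[C@@]5(C)OC[C@H](C)[C@H]5Cc4c3O[Si](C(C)C)(C(C)C)C(C)C)ccc2O1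
F6 | step 11 | methyl lactol from F5 (2-hydroxy-2,4-dimethyloxolan-3-yl)methyl compound, anomeric mixture | C=C(C)[C@@H]1Cc2cc(Cc3c(O)c(C[C@@H]4[C@@H](C)COC4(C)O)c4O[C@@]5(C)OC[C@H](C)[C@H]5Cc4c3O[Si](C(C)C)(C(C)C)C(C)C)ccc2O1
F7 | step 4 | racemic 2-(prop-1-en-2-yl)-2,3-dihydro-1-benzofuran-5-carbaldehyde | C=C(C)C1Cc2cc(C=O)ccc2O1
F8 | step 4 | racemic [2-(prop-1-en-2-yl)-2,3-dihydro-1-benzofuran-5-yl]methanol | C=C(C)C1Cc2cc(CO)ccc2O1
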